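**Retrosynthetic overview**

1. Target diacid ⇐ its bicyclic dimethyl ester (ester hydrolysis last).
2. Bicyclic diester ⇐ acyclic (2R)-oxiranyl diene diester: one Lewis-acid operation makes the C16–C1 bond (14-membered carbocycle, formed first) and then the O14–C15 bond (oxolane, from the resulting tertiary cation), setting C1.
3. Epoxy diester ⇐ dimethyl (R)-malate (supplies C13) + a primary iodide: Fráter–Seebach alkylation sets C12, then ester reduction and epoxide closure.
4. Iodide ⇐ Evans allylation (sets C8) of the N-acyl oxazolidinone of (5Z)-6,10-dimethylundeca-5,9-dienoic acid, then hydrozirconation–iodination.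
5. That acid ⇐ nerol (supplies the Z-trisubstituted olefin and the isopropylidene terminus) + a three-carbon Grignard unit.

Assumption: the SMILES is taken as drawn, i.e. (1R,4Z,8R,12S,13S)-4,15,15-trimethyl-14-oxabicyclo[11.2.1]hexadec-4-ene-8,12-dicarboxylic acid; these target locants (C1 = ring CH bonded to CMe2, C8 and C12 = CH–CO2H, C13 = O–CH, O14, C15 = CMe2, C16 = bridging CH2) are used whenever a position is discussed.

**Route**

Step 1
Reactants: 1 nerol
Product: 2 (2Z)-1-bromo-3,7-dimethylocta-2,6-diene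
Conditions: PBr3 (0.4 equiv), Et2O, −10 °C
Reagents that add atoms: phosphorus tribromide, BrP(Br)Br
Why: PBr3 bromination is an SN2 displacement of the phosphite ester at the primary allylic carbon, which at −10 °C proceeds without allylic transposition and keeps the Z olefin.

Step 2
Reactants: 2 (2Z)-1-bromo-3,7-dimethylocta-2,6-diene; 3 3-chloropropan-1-ol
Product: 5 (5Z)-6,10-dimethylundeca-5,9-dien-1-ol, via ClMg(CH2)3OMgCl 4 (not isolated)
Conditions: 3, i-PrMgCl, THF, −20 °C; Mg, reflux; then 2, Li2CuCl4 (3 mol %), −20 → 0 °C; aq NH4Cl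
Reagents that add atoms: none
Why: Copper-catalysed Grignard cross-coupling (Li2CuCl4) of a primary allylic bromide is an SN2 (α) attack that retains the Z geometry, and 4 carries the hydroxyl as an inert magnesium alkoxide.

Step 3
Reactants: 5 (5Z)-6,10-dimethylundeca-5,9-dien-1-ol
Product: 7 (5Z)-6,10-dimethylundeca-5,9-dienoic acid, via (5Z)-6,10-dimethylundeca-5,9-dienal 6 (not isolated)
Conditions: TEMPO (20 mol %), PhI(OAc)2 (2.2 equiv), MeCN/H2O 1:1, rt
Reagents that add atoms: water, O
Why: Oxoammonium (TEMPO/PhI(OAc)2) oxidation takes the primary alcohol through the aldehyde hydrate to the acid under near-neutral conditions that neither attack nor isomerise the trisubstituted olefins.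

Step 4
Reactants: 7 (5Z)-6,10-dimethylundeca-5,9-dienoic acid; 8 (4R)-4-benzyl-1,3-oxazolidin-2-one
Product: 10 (4R)-4-benzyl-3-[(5Z)-6,10-dimethylundeca-5,9-dienoyl]-1,3-oxazolidin-2-one, via mixed pivalic anhydride 9 (not isolated)
Conditions: t-BuCOCl, Et3N, THF, −20 °C; then 8, LiCl, −20 °C → rt
Reagents that add atoms: none
Why: Mixed-anhydride N-acylation, in which the LiCl/Et3N-activated oxazolidinone attacks the less hindered carbonyl of the pivalic anhydride.

Step 5
Reactants: 10 (4R)-4-benzyl-3-[(5Z)-6,10-dimethylundeca-5,9-dienoyl]-1,3-oxazolidin-2-one; 11 allyl iodide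
Product: 13 (4R)-4-benzyl-3-[(2S,5Z)-6,10-dimethyl-2-(prop-2-en-1-yl)undeca-5,9-dienoyl]-1,3-oxazolidin-2-one, via sodium Z-enolate 12 (not isolated)
Conditions: NaN(SiMe3)2, THF, −78 °C; 11, −78 → −45 °C
Reagents that add atoms: none
Why: Evans asymmetric alkylation, in which the chelated Z sodium enolate is allylated on the face opposite the benzyl group of the (R)-auxiliary, setting C8 of the target (here 2S, dr ≥ 95:5 expected).

Step 6
Reactants: 13 (4R)-4-benzyl-3-[(2S,5Z)-6,10-dimethyl-2-(prop-2-en-1-yl)undeca-5,9-dienoyl]-1,3-oxazolidin-2-one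
Product: 14 methyl (2S,5Z)-6,10-dimethyl-2-(prop-2-en-1-yl)undeca-5,9-dienoate
Conditions: MeMgBr, MeOH, 0 °C (MeOMgBr formed in the flask)
Reagents that add atoms: methanol, CO
Why: Exocyclic transesterification with MeOMgBr removes the auxiliary without epimerising the α-stereocentre and returns 8 for reuse.

Step 7
Reactants: 14 methyl (2S,5Z)-6,10-dimethyl-2-(prop-2-en-1-yl)undeca-5,9-dienoate
Product: 16 methyl (2S,5Z)-2-(3-iodopropyl)-6,10-dimethylundeca-5,9-dienoate, via primary alkylzirconocene chloride 15 (not isolated)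
Conditions: Cp2Zr(H)Cl (1.5 equiv), THF, rt, 1 h; then I2, 0 °C
Reagents that add atoms: iodine, II
Why: Hydrozirconation–iodination, in which Cp2Zr(H)Cl adds anti-Markovnikov only to the monosubstituted alkene (trisubstituted olefins are inert on this time scale) and iodine cleaves the primary C–Zr bond, leaving the stereocentre untouched.

Step 8
Reactants: 16 methyl (2S,5Z)-2-(3-iodopropyl)-6,10-dimethylundeca-5,9-dienoate; 17 dimethyl (R)-malate
Product: 19 dimethyl (2R,3S)-2-hydroxy-3-[(4R,7Z)-4-(methoxycarbonyl)-8,12-dimethyltrideca-7,11-dien-1-yl]butanedioate, via dilithium alkoxide-enolate of dimethyl (R)-malate 18 (not isolated)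
Conditions: 17 (3 equiv), LiN(i-Pr)2 (6.1 equiv), THF, −78 → −20 °C; then 16, DMPU, −78 → −10 °C; AcOH
Reagents that add atoms: none
Why: Fráter–Seebach alkylation, in which the lithium alkoxide–enolate chelate is alkylated anti to its C2 ester substituent, so C12 of the target is set 2,3-anti to the chiral-pool carbinol (2R,3S, dr about 9:1 expected), with 18 in excess and kept below −10 °C so the α-branched ester of 16 is neither enolised nor acylated.

Step 9
Reactants: 19 dimethyl (2R,3S)-2-hydroxy-3-[(4R,7Z)-4-(methoxycarbonyl)-8,12-dimethyltrideca-7,11-dien-1-yl]butanedioate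
Product: 20 dimethyl (2S,6R)-2-[(1R)-1,2-dihydroxyethyl]-6-[(3Z)-4,8-dimethylnona-3,7-dien-1-yl]heptanedioate
Conditions: BH3·SMe2 (1.05 equiv), THF, 0 °C → rt; NaBH4 (5 mol %); MeOH
Reagents that add atoms: none
Why: Hydroxyl-directed borane reduction, in which the alkoxyborane formed at the free hydroxyl delivers hydride only to the adjacent α-hydroxy ester, leaving the other two esters and (with one equivalent of borane) the olefins untouched; no stereocentre is affected.

Step 10
Reactants: 20 dimethyl (2S,6R)-2-[(1R)-1,2-dihydroxyethyl]-6-[(3Z)-4,8-dimethylnona-3,7-dien-1-yl]heptanedioate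
Product: 22 dimethyl (2S,6R)-6-[(3Z)-4,8-dimethylnona-3,7-dien-1-yl]-2-[(2R)-oxiran-2-yl]heptanedioate, via primary monotosylate 21 (not isolated)
Conditions: TsCl (1.05 equiv), Bu2SnO (2 mol %), Et3N, CH2Cl2, 0 °C; then K2CO3, MeOH, 0 °C
Reagents that add atoms: none
Why: Tin-acetal-catalysed sulfonylation is selective for the primary hydroxyl, and the secondary alkoxide then closes the epoxide by intramolecular Williamson displacement, so the carbinol configuration is retained.

Step 11
Reactants: 22 dimethyl (2S,6R)-6-[(3Z)-4,8-dimethylnona-3,7-dien-1-yl]-2-[(2R)-oxiran-2-yl]heptanedioate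
Product: 24 dimethyl (1R,4Z,8R,12S,13S)-4,15,15-trimethyl-14-oxabicyclo[11.2.1]hexadec-4-ene-8,12-dicarboxylate, via ring-opened tertiary carbocation borate zwitterion 23 (not isolated)
Conditions: B(C6F5)3 (20 mol %), 2,6-di-tert-butyl-4-methylpyridine (0.5 equiv), CH2Cl2, −30 → 0 °C, slow addition of 22 (final 0.5 mM)
Reagents that add atoms: none
Why: Proposed new method: a biomimetic cation–olefin macrocyclisation terminated by oxygen, i.e. an intramolecular formal (3+2) epoxide–alkene annulation; B(C6F5)3 (no transferable halide) activates the epoxide, the ester-bearing neighbour disfavours C13–O ionisation (no Meinwald shift), so the productive path is SN2-type attack of the isopropylidene terminus on the primary C16 (14-membered ring; attack by the internal olefin would need a strained 10-membered ring) to give cation 23, whose borate-bound alkoxide closes the five-membered ether at C15 and releases the catalyst; C13 keeps the malate configuration because its C–O bond is never broken, and C1 is set by 1,3-induction in a staggered open transition state with the bulky CMe2 terminus anti to C13 and the ring tether on the side of the C13 hydrogen, which corresponds to the 1,13-trans ether; closest known chemistry: Lewis-acid epoxide-initiated cation–olefin cyclisations in which the epoxide oxygen captures the final cation, Lewis-acid (3+2) annulations of aryl epoxides with alkenes, and the SnCl4-induced 14-membered cembranoid closure of an acyl cation onto a terminal isopropylidene group.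

Step 12
Reactants: 24 dimethyl (1R,4Z,8R,12S,13S)-4,15,15-trimethyl-14-oxabicyclo[11.2.1]hexadec-4-ene-8,12-dicarboxylate
Product: 25 (1R,4Z,8R,12S,13S)-4,15,15-trimethyl-14-oxabicyclo[11.2.1]hexadec-4-ene-8,12-dicarboxylic acid
Conditions: Me3SnOH (10 equiv), ClCH2CH2Cl, 80 °C; then 1 M HCl
Reagents that add atoms: trimethyltin hydroxide, C[Sn](C)(C)O
Why: Me3SnOH ester hydrolysis goes through a tin carboxylate under mild, non-epimerising conditions, so both α-stereocentres and the β-alkoxy ester (no retro-oxa-Michael opening) survive.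

**Compound list**

1 | nerol, (2Z)-3,7-dimethylocta-2,6-dien-1-ol | CC(C)=CCC/C(C)=C\CO | starting material
2 | neryl bromide, (2Z)-1-bromo-3,7-dimethylocta-2,6-diene | CC(C)=CCC/C(C)=C\CBr | intermediate
3 | 3-chloropropan-1-ol | OCCCCl | starting material
4 | ClMg(CH2)3OMgCl, chloromagnesium 3-(chloromagnesio)propan-1-olate | Cl[Mg]CCCO[Mg]Cl | intermediate (not isolated)
5 | (5Z)-6,10-dimethylundeca-5,9-dien-1-ol | CC(C)=CCC/C(C)=C\CCCCO | intermediate
6 | (5Z)-6,10-dimethylundeca-5,9-dienal | CC(C)=CCC/C(C)=C\CCCC=O | intermediate (not isolated)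
7 | (5Z)-6,10-dimethylundeca-5,9-dienoic acid | CC(C)=CCC/C(C)=C\CCCC(=O)O | intermediate
8 | (4R)-4-benzyl-1,3-oxazolidin-2-one | O=C1N[C@H](Cc2ccccc2)CO1 | starting material
9 | (5Z)-6,10-dimethylundeca-5,9-dienoic pivalic anhydride | CC(C)=CCC/C(C)=C\CCCC(=O)OC(=O)C(C)(C)C | intermediate (not isolated)
10 | (4R)-4-benzyl-3-[(5Z)-6,10-dimethylundeca-5,9-dienoyl]-1,3-oxazolidin-2-one | CC(C)=CCC/C(C)=C\CCCC(=O)N1[C@H](Cc2ccccc2)COC1=O | intermediate
11 | allyl iodide, 3-iodoprop-1-ene | C=CCI | starting material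
12 | sodium (Z)-enolate of 10 | [Na+].[O-]/C(=C\CC/C=C(C)\CCC=C(C)C)N1[C@H](Cc2ccccc2)COC1=O | intermediate (not isolated)
13 | (4R)-4-benzyl-3-[(2S,5Z)-6,10-dimethyl-2-(prop-2-en-1-yl)undeca-5,9-dienoyl]-1,3-oxazolidin-2-one | CC(C)=CCC/C(C)=C\CC[C@@H](CC=C)C(=O)N1[C@H](Cc2ccccc2)COC1=O | intermediate
14 | methyl (2S,5Z)-6,10-dimethyl-2-(prop-2-en-1-yl)undeca-5,9-dienoate | CC(C)=CCC/C(C)=C\CC[C@@H](CC=C)C(=O)OC | intermediate
15 | methyl (2S,5Z)-2-{3-[chlorobis(cyclopentadienyl)zirconio]propyl}-6,10-dimethylundeca-5,9-dienoate | CC(C)=CCC/C(C)=C\CC[C@@H](CCC[Zr](Cl)(C1C=CC=C1)C1C=CC=C1)C(=O)OC | intermediate (not isolated)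
16 | methyl (2S,5Z)-2-(3-iodopropyl)-6,10-dimethylundeca-5,9-dienoate | CC(C)=CCC/C(C)=C\CC[C@@H](CCCI)C(=O)OC | intermediate
17 | dimethyl (R)-malate, dimethyl (2R)-2-hydroxybutanedioate | COC(=O)C[C@@H](O)C(=O)OC | starting material
18 | dilithium alkoxide-enolate of dimethyl (R)-malate | [Li+].[Li+].COC(=O)[C@H]([O-])C=C([O-])OC | intermediate (not isolated)
19 | dimethyl (2R,3S)-2-hydroxy-3-[(4R,7Z)-4-(methoxycarbonyl)-8,12-dimethyltrideca-7,11-dien-1-yl]butanedioate | CC(C)=CCC/C(C)=C\CC[C@@H](CCC[C@H](C(=O)OC)[C@@H](O)C(=O)OC)C(=O)OC | intermediate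
20 | dimethyl (2S,6R)-2-[(1R)-1,2-dihydroxyethyl]-6-[(3Z)-4,8-dimethylnona-3,7-dien-1-yl]heptanedioate | CC(C)=CCC/C(C)=C\CC[C@@H](CCC[C@H](C(=O)OC)[C@@H](O)CO)C(=O)OC | intermediate
21 | dimethyl (2S,6R)-6-[(3Z)-4,8-dimethylnona-3,7-dien-1-yl]-2-[(1R)-1-hydroxy-2-(4-methylbenzenesulfonyloxy)ethyl]heptanedioate | CC(C)=CCC/C(C)=C\CC[C@@H](CCC[C@H](C(=O)OC)[C@@H](O)COS(=O)(=O)c1ccc(C)cc1)C(=O)OC | intermediate (not isolated)
22 | dimethyl (2S,6R)-6-[(3Z)-4,8-dimethylnona-3,7-dien-1-yl]-2-[(2R)-oxiran-2-yl]heptanedioate | CC(C)=CCC/C(C)=C\CC[C@@H](CCC[C@H](C(=O)OC)[C@@H]1CO1)C(=O)OC | intermediate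
23 | zwitterion: 14-membered ring closed (C16–C1), 2-propyl cation on C1, C13 oxygen bound as O–B(C6F5)3 borate | C[C+](C)[C@@H]1CC/C(C)=C\CC[C@H](C(=O)OC)CCC[C@H](C(=O)OC)[C@@H](O[B-](c2c(F)c(F)c(F)c(F)c2F)(c2c(F)c(F)c(F)c(F)c2F)c2c(F)c(F)c(F)c(F)c2F)C1 | intermediate (not isolated)
24 | dimethyl (1R,4Z,8R,12S,13S)-4,15,15-trimethyl-14-oxabicyclo[11.2.1]hexadec-4-ene-8,12-dicarboxylate | C/C1=C/CC[C@H](C(=O)OC)CCC[C@H](C(=O)OC)[C@@H]2C[C@@H](CC1)C(C)(C)O2 | intermediate
25 | (1R,4Z,8R,12S,13S)-4,15,15-trimethyl-14-oxabicyclo[11.2.1]hexadec-4-ene-8,12-dicarboxylic acid | C/C1=C/CC[C@H](C(=O)O)CCC[C@H](C(=O)O)[C@@H]2C[C@@H](CC1)C(C)(C)O2 | target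

**Step count**

Total steps: 12. Longest linear sequence: 12 steps (1 → 25); compounds 3, 8, 11 and 17 are bought.

**Steps most likely to fail**

Step 11 is the main risk. The alkene must attack a primary epoxide carbon through a 14-membered transition state with no direct precedent. Competing outcomes are oligomers, attack by the C4=C5 olefin, loss of a proton from 23 to give an isopropenyl alcohol, capture of the cation by the C4=C5 olefin, and the C1 epimer (the cis ether), which would have to be separated by chromatography. The fallback sets out from diol 20 and comes back at 24; it closes the carbocycle by a carbonyl-ene reaction and makes the ether afterwards. Et3SiCl and imidazole give dimethyl (2S,6R)-2-[(1R)-1,2-bis(triethylsilyloxy)ethyl]-6-[(3Z)-4,8-dimethylnona-3,7-dien-1-yl]heptanedioate F1. Swern oxidation ((COCl)2, DMSO, then Et3N) converts only the primary silyl ether into the aldehyde dimethyl (2S,6R)-6-[(3Z)-4,8-dimethylnona-3,7-dien-1-yl]-2-[(1R)-2-oxo-1-(triethylsilyloxy)ethyl]heptanedioate F2. Me2AlCl in CH2Cl2 at −78 °C under high dilution joins the isopropylidene terminus to the aldehyde carbon (the same C16–C1 bond) and gives the 14-membered homoallylic alcohol dimethyl 3-hydroxy-7-methyl-4-(prop-1-en-2-yl)-2-(triethylsilyloxy)cyclotetradec-7-ene-1,11-dicarboxylate F3. HF·pyridine followed by catalytic camphorsulfonic acid removes the silyl group and adds the C13 hydroxyl across the isopropenyl group (Markovnikov) to give the 16-hydroxy derivative of 24 F4. 1,1'-Thiocarbonyldiimidazole then gives the 16-O-(imidazol-1-ylthiocarbonyl) derivative of 24 F5, and Bu3SnH/AIBN (Barton–McCombie) removes the C16 oxygen to give 24.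

Step 8 is the second risk. A malate dianion is alkylated with an unactivated primary iodide; the yield is likely moderate, and the α-branched ester of 16 could be epimerised or acylated during the long reaction time. The fallback sets out from alkene 14 and comes back at 19; it uses an electrophile that reacts at −78 °C, where proton transfer and ester condensation are frozen out. 9-BBN, then NaBO3, gives methyl (2S,5Z)-2-(3-hydroxypropyl)-6,10-dimethylundeca-5,9-dienoate F6. Tf2O and 2,6-lutidine at −78 °C give methyl (2S,5Z)-6,10-dimethyl-2-[3-(trifluoromethanesulfonyloxy)propyl]undeca-5,9-dienoate F7, which is added directly to dianion 18 at −78 °C to give 19.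

Step 10 is the third risk. The β,γ-epoxy ester 22 has an acidic α-hydrogen and can open under base to the γ-hydroxy enoate, and diol 20 can lactonise. The fallback sets out from diol 20 and comes back at 22; it avoids base altogether. CBr4/PPh3 at 0 °C (Appel) brominates only the primary hydroxyl to give dimethyl (2S,6R)-2-[(1R)-2-bromo-1-hydroxyethyl]-6-[(3Z)-4,8-dimethylnona-3,7-dien-1-yl]heptanedioate F8, and Ag2O in MeCN closes the epoxide under neutral conditions to give 22.

**Further compounds**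

F1 | step 11 | dimethyl (2S,6R)-2-[(1R)-1,2-bis(triethylsilyloxy)ethyl]-6-[(3Z)-4,8-dimethylnona-3,7-dien-1-yl]heptanedioate | CC(C)=CCC/C(C)=C\CC[C@@H](CCC[C@H](C(=O)OC)[C@@H](O[Si](CC)(CC)CC)CO[Si](CC)(CC)CC)C(=O)OC
F2 | step 11 | dimethyl (2S,6R)-6-[(3Z)-4,8-dimethylnona-3,7-dien-1-yl]-2-[(1R)-2-oxo-1-(triethylsilyloxy)ethyl]heptanedioate | CC(C)=CCC/C(C)=C\CC[C@@H](CCC[C@H](C(=O)OC)[C@@H](O[Si](CC)(CC)CC)C=O)C(=O)OC
F3 | step 11 | dimethyl 3-hydroxy-7-methyl-4-(prop-1-en-2-yl)-2-(triethylsilyloxy)cyclotetradec-7-ene-1,11-dicarboxylate (7Z; ring stereocentres as in 24; C3 carbinol epimers) | CC(=C)[C@@H]1CC/C(C)=C\CC[C@H](C(=O)OC)CCC[C@H](C(=O)OC)[C@@H](O[Si](CC)(CC)CC)C1O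
F4 | step 11 | 16-hydroxy derivative of 24, dimethyl 16-hydroxy-4,15,15-trimethyl-14-oxabicyclo[11.2.1]hexadec-4-ene-8,12-dicarboxylate (C16 epimers) | C/C1=C/CC[C@H](C(=O)OC)CCC[C@H](C(=O)OC)[C@@H]2C(O)[C@@H](CC1)C(C)(C)O2
F5 | step 11 | 16-O-(imidazol-1-ylthiocarbonyl) derivative of 24 | C/C1=C/CC[C@H](C(=O)OC)CCC[C@H](C(=O)OC)[C@@H]2C(OC(=S)n3ccnc3)[C@@H](CC1)C(C)(C)O2
F6 | step 8 | methyl (2S,5Z)-2-(3-hydroxypropyl)-6,10-dimethylundeca-5,9-dienoate | CC(C)=CCC/C(C)=C\CC[C@@H](CCCO)C(=O)OC
F7 | step 8 | methyl (2S,5Z)-6,10-dimethyl-2-[3-(trifluoromethanesulfonyloxy)propyl]undeca-5,9-dienoate | CC(C)=CCC/C(C)=C\CC[C@@H](CCCOS(=O)(=O)C(F)(F)F)C(=O)OC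
F8 | step 10 | dimethyl (2S,6R)-2-[(1R)-2-bromo-1-hydroxyethyl]-6-[(3Z)-4,8-dimethylnona-3,7-dien-1-yl]heptanedioate | CC(C)=CCC/C(C)=C\CC[C@@H](CCC[C@H](C(=O)OC)[C@@H](O)CBr)C(=O)OC
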